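## Retrosynthetic overview

1. Target 16 ⇐ 15 (loss of the O7 methoxymethyl group) ⇐ 10. The strategy rests on one feature: the C8 prenyl group of ring A lies para to O5, and the C5' 1,1-dimethylallyl group of ring B (quaternary carbon on C5') lies ortho to O4'. Both C-allyl units are therefore [3,3] images of O-prenyl ethers at O5 and O4' (Claisen–Cope on ring A, ortho-Claisen on ring B).
2. 10 ⇐ chromone 4 + arylboronic acid 9. The C2–C1' bond and the only stereocentre (C2, S) come from a rhodium-catalysed asymmetric 1,4-addition.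
3. 4 ⇐ 5,7-dihydroxychromone 1 (MOM at O7, then prenyl at O5); 9 ⇐ 4-bromo-3-methoxyphenol 5 (O-prenylation, then Br to B(OH)2).
4. Ring order: no ring is built. Rings A and C are bought as the chromone and ring B as the bromophenol; ring C only changes from pyranone to dihydropyranone in the 1,4-addition.

Key step: step 6

Abbreviations: prenyl = 3-methylbut-2-en-1-yl; 1,1-dimethylallyl = 2-methylbut-3-en-2-yl; MOM = methoxymethyl; fod = 6,6,7,7,8,8,8-heptafluoro-2,2-dimethyloctane-3,5-dionate; MeO-F12-BIPHEP = 6,6'-dimethoxy-2,2'-bis[bis(3,4,5-trifluorophenyl)phosphino]-1,1'-biphenyl. Flavanone numbering: ring C O1–C4, ring A C5–C8, ring B C1'–C6'.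

Assumption: the (S)-biaryl bisphosphine is taken to deliver the aryl group to the Re face of C2 (which gives 2S), by analogy with its sense of induction on 2-cyclohexenone; if the first run shows the opposite sense, the (R)-ligand is used and nothing else changes.

## Route

Step 1
Reactants: 1 5,7-dihydroxychromone
Product: 2 5-hydroxy-7-(methoxymethoxy)chromone
Conditions: MOMCl (1.1 equiv), K2CO3 (1.5 equiv), acetone, 0 °C to rt
Reagents that add atoms: chloromethyl methyl ether COCCl
Why: Williamson-type O-alkylation in which the 7-OH is the more acidic, vinylogous-acid hydroxyl while the 5-OH is held in a hydrogen bond to the C4 carbonyl, so one equivalent of the chloride should go to O7 only.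

Step 2
Reactants: 2 5-hydroxy-7-(methoxymethoxy)chromone; 3 prenyl bromide
Product: 4 7-(methoxymethoxy)-5-(prenyloxy)chromone
Conditions: K2CO3 (2 equiv), DMF, 50 °C
Reagents that add atoms: none
Why: Williamson ether synthesis (SN2 at the primary allylic bromide) on the only remaining hydroxyl; carbonate in a dipolar aprotic solvent breaks the hydrogen bond and favours O- over C-alkylation, and the chromone and the MOM acetal are stable to carbonate.

Step 3
Reactants: 5 4-bromo-3-methoxyphenol; 3 prenyl bromide
Product: 6 1-bromo-2-methoxy-4-(prenyloxy)benzene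
Conditions: K2CO3 (1.5 equiv), acetone, reflux
Reagents that add atoms: none
Why: Williamson ether synthesis of an unhindered phenol with a reactive allylic bromide, to which the aryl bromide is inert.

Step 4
Reactants: 6 1-bromo-2-methoxy-4-(prenyloxy)benzene
Product: 9 [2-methoxy-4-(prenyloxy)phenyl]boronic acid, via aryllithium 7 (not isolated), via lithium aryltriisopropoxyborate 8 (not isolated)
Conditions: n-BuLi (1.05 equiv), THF, −78 °C; B(OiPr)3 (1.5 equiv), −78 to 0 °C; 1 M HCl, 0 °C, 10 min
Reagents that add atoms: triisopropyl borate CC(C)OB(OC(C)C)OC(C)C; water O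
Why: Bromine–lithium exchange is faster at −78 °C than ortho-metalation or attack on the allyl ether, the aryllithium is trapped by the borate as its ate complex, and brief cold dilute acid hydrolyses the B–O bonds without cleaving the aryl prenyl ether.

Step 5
Reactants: 4 7-(methoxymethoxy)-5-(prenyloxy)chromone; 9 [2-methoxy-4-(prenyloxy)phenyl]boronic acid
Product: 10 (2S)-2'-methoxy-7-(methoxymethoxy)-5,4'-bis(prenyloxy)flavanone
Conditions: [Rh(OH)((S)-MeO-F12-BIPHEP)]2 (1.5 mol %), 9 (3 equiv, in portions), CH2Cl2/H2O 10:1, 30 °C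
Reagents that add atoms: none
Why: Hayashi–Miyaura asymmetric 1,4-addition in which the arylrhodium species from transmetalation inserts C2=C3 of the chromone and the rhodium enolate is protonated by water; the C2 stereocentre is set by the C2-symmetric bisphosphine on monovalent rhodium, which exposes one enantioface of the bound chromone (aryl delivery to the Re face of C2 gives 2S), and the base-free two-phase medium keeps the flavanone from ring-opening or taking up a second aryl group.

Step 6
Reactants: 10 (2S)-2'-methoxy-7-(methoxymethoxy)-5,4'-bis(prenyloxy)flavanone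
Product: 15 (2S)-5,4'-dihydroxy-2'-methoxy-7-(methoxymethoxy)-5'-(1,1-dimethylallyl)-8-prenylflavanone, via ring-A C6 ortho-dienone 11 (not isolated), via ring-A C8 para-dienone 12 (not isolated), via 8-prenyl-4'-prenyloxyflavanone 13 (not isolated), via ring-B C5' ortho-dienone 14 (not isolated)
Conditions: Eu(fod)3 (0.2 equiv), NaHCO3 (1 equiv), PhCl, argon, 85 °C until 13 has formed, then 120 °C
Reagents that add atoms: none
Why: Trivalent europium in Eu(fod)3 chelates O5 and the C4 carbonyl, so at 85 °C the O5 prenyl group undergoes an aromatic Claisen [3,3] shift to C6, the only free ortho position; the crowded C6 dienone 11 passes the allyl unit on by a Cope [3,3] shift to C8 and dienone 12 enolises to the chelated phenol 13, which forms the C8–CH2 bond with the prenyl connectivity restored. In the hotter stage the 4'-O-prenyl ether, which has no chelating neighbour and is the slower half, undergoes a single ortho-Claisen [3,3] shift to C5' and dienone 14 enolises, which forms the bond from C5' to the quaternary carbon of the inverted 1,1-dimethylallyl unit. The closest known reactions are the europium-promoted para-Claisen–Cope rearrangement of 5-O-prenylflavanones to 8-prenylflavanones and the thermal or lanthanide-assisted Claisen rearrangement of 3-methoxyphenyl prenyl ethers to ortho-(1,1-dimethylallyl)phenols. No ring is closed and no stereocentre is made; C2 is a spectator that survives only if ring C does not open to the chalcone, which is why a weak oxophilic Lewis acid, a hydrogencarbonate buffer and temperatures well below those of uncatalysed prenyl ether rearrangements are chosen. On ring A the step needs the Cope shift to win over enolisation at C6, and the strain of a tertiary carbon wedged between the europium-bound O5 and the O7 MOM group secures it. On ring B it needs C5' over C3', and C3' is shut off because it lies between the C2' methoxy group and O4', while the substituted para carbon C1' stops the migration at the ortho stage.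

Step 7
Reactants: 15 (2S)-5,4'-dihydroxy-2'-methoxy-7-(methoxymethoxy)-5'-(1,1-dimethylallyl)-8-prenylflavanone
Product: 16 (2S)-5,7,4'-trihydroxy-2'-methoxy-5'-(1,1-dimethylallyl)-8-prenylflavanone (CNP0308136.1)
Conditions: 3 M HCl (aq)/MeOH 1:5, 40 °C
Reagents that add atoms: none
Why: Acid-catalysed solvolysis of the MOM acetal (transacetalisation to dimethoxymethane), run dilute and only warm so that neither the prenyl and 1,1-dimethylallyl alkenes add to the neighbouring phenols nor the C2–O1 bond ionises, while the phenols, the aryl methyl ether and the ketone are untouched.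

## Compound list

1 | 5,7-dihydroxychromone (5,7-dihydroxy-4H-chromen-4-one) | O=c1ccoc2cc(O)cc(O)c12 | starting material
2 | 5-hydroxy-7-(methoxymethoxy)chromone | O=c1ccoc2cc(OCOC)cc(O)c12 | intermediate
3 | prenyl bromide (1-bromo-3-methylbut-2-ene) | CC(C)=CCBr | starting material
4 | 7-(methoxymethoxy)-5-(prenyloxy)chromone | O=c1ccoc2cc(OCOC)cc(OCC=C(C)C)c12 | intermediate
5 | 4-bromo-3-methoxyphenol | COc1cc(O)ccc1Br | starting material
6 | 1-bromo-2-methoxy-4-(prenyloxy)benzene | COc1cc(OCC=C(C)C)ccc1Br | intermediate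
7 | [2-methoxy-4-(prenyloxy)phenyl]lithium | [Li]c1ccc(OCC=C(C)C)cc1OC | intermediate
8 | lithium [2-methoxy-4-(prenyloxy)phenyl]tri(propan-2-yloxy)borate | [Li+].COc1cc(OCC=C(C)C)ccc1[B-](OC(C)C)(OC(C)C)OC(C)C | intermediate
9 | [2-methoxy-4-(prenyloxy)phenyl]boronic acid | COc1cc(OCC=C(C)C)ccc1B(O)O | intermediate
10 | (2S)-2'-methoxy-7-(methoxymethoxy)-5,4'-bis(prenyloxy)flavanone | CC(C)=CCOc1ccc([C@@H]2CC(=O)c3c(OCC=C(C)C)cc(OCOC)cc3O2)c(OC)c1 | intermediate
11 | ring-A C6 ortho-dienone: (2S)-6-(1,1-dimethylallyl)-2'-methoxy-7-(methoxymethoxy)-4'-(prenyloxy)-2,3-dihydro-6H-chromene-4,5-dione, both epimers at C6 | CC(C)=CCOc1ccc([C@@H]2CC(=O)C3=C(O2)C=C(OCOC)C(C(C)(C)C=C)C3=O)c(OC)c1 | intermediate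
12 | ring-A C8 para-dienone: (2S)-2'-methoxy-7-(methoxymethoxy)-8-prenyl-4'-(prenyloxy)-2,3-dihydro-8H-chromene-4,5-dione, both epimers at C8 | CC(C)=CCOc1ccc([C@@H]2CC(=O)C3=C(O2)C(CC=C(C)C)C(OCOC)=CC3=O)c(OC)c1 | intermediate
13 | (2S)-5-hydroxy-2'-methoxy-7-(methoxymethoxy)-8-prenyl-4'-(prenyloxy)flavanone | CC(C)=CCOc1ccc([C@@H]2CC(=O)c3c(O)cc(OCOC)c(CC=C(C)C)c3O2)c(OC)c1 | intermediate
14 | ring-B C5' ortho-dienone: the cyclohexa-2,4-dienone tautomer of 15 with C4'=O and an sp3 C5' carrying H and the 1,1-dimethylallyl group, both epimers at C5' | C=CC(C)(C)C1C=C([C@@H]2CC(=O)c3c(O)cc(OCOC)c(CC=C(C)C)c3O2)C(OC)=CC1=O | intermediate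
15 | (2S)-5,4'-dihydroxy-2'-methoxy-7-(methoxymethoxy)-5'-(1,1-dimethylallyl)-8-prenylflavanone | C=CC(C)(C)c1cc([C@@H]2CC(=O)c3c(O)cc(OCOC)c(CC=C(C)C)c3O2)c(OC)cc1O | intermediate
16 | (2S)-5,7,4'-trihydroxy-2'-methoxy-5'-(1,1-dimethylallyl)-8-prenylflavanone (CNP0308136.1) | C=CC(C)(C)c1cc([C@@H]2CC(=O)c3c(O)cc(O)c(CC=C(C)C)c3O2)c(OC)cc1O | target

## Step count

Total: 7 steps. Longest linear sequence: 5 steps (1 → 2 → 4 → 10 → 15 → 16 through steps 1, 2, 5, 6, 7; the arm from 5 through steps 3, 4, 5, 6, 7 is equally long).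

## Steps most likely to fail, with fallbacks

**Step 6 (key step).** Three processes may spoil it. The ring-B [3,3] shift may not start below the temperature at which ring C opens reversibly to the chalcone, with loss of configuration at C2. The C6 dienone may enolise before the Cope shift, which strands the allyl unit at C6. The ortho-(1,1-dimethylallyl)phenol may rearrange further during the hotter stage. The fallback takes the ring-B shift out of the flavanone stage; it sets out from compounds 6 and 4 and comes back at compound 16. Bromide 6 is heated alone (N,N-diethylaniline, 185 °C), where no stereocentre is at risk, and should give 4-bromo-5-methoxy-2-(2-methylbut-3-en-2-yl)phenol F1. MOMCl and NaH in DMF give its methoxymethyl ether F2. Bromine–lithium exchange and borate quench as in step 4 give [2-methoxy-4-(methoxymethoxy)-5-(2-methylbut-3-en-2-yl)phenyl]boronic acid F3. The 1,4-addition to chromone 4 as in step 5 gives (2S)-2'-methoxy-7,4'-bis(methoxymethoxy)-5'-(1,1-dimethylallyl)-5-(prenyloxy)flavanone F4. Eu(fod)3 and NaHCO3 in PhCl at 85 °C then have to run only the chelation-assisted Claisen–Cope shift and should give the 7,4'-bis(methoxymethyl) ether of the target F5. HCl in MeOH as in step 7 removes both MOM groups and gives 16.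

**Step 5.** Protodeboronation of the electron-rich, ortho-substituted boronic acid may outrun transmetalation, insertion into the 5-alkoxychromone may be slow with a bisphosphine complex, or enantioface discrimination may be poor with the ortho-methoxyaryl group. The fallback gives up asymmetric catalysis for a racemic addition with resolution and recycling; it sets out from compounds 4 and 9 and comes back at compound 10. The more reactive achiral diene complex [Rh(OH)(cod)]2 (cod = 1,5-cyclooctadiene) in dioxane/H2O at 40 °C should give racemic 2'-methoxy-7-(methoxymethoxy)-5,4'-bis(prenyloxy)flavanone F6. Preparative chromatography on an amylose tris(3,5-dimethylphenylcarbamate) phase separates 10 from the (2R)-antipode F7. F7 is returned to F6 by NaOAc in EtOH at reflux, through reversible opening to the 2'-hydroxychalcone F8, and is resolved again.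

**Step 7.** Acid may promote addition of the freed 7-OH or the 4'-OH across the neighbouring alkene (chroman or dihydrobenzofuran formation), or the benzylic C2–O1 bond may ionise with help from the 2'-methoxy and 4'-hydroxy groups, with loss of configuration. The fallback replaces the acid-labile acetal at O7 by a silyl ether that is removed with fluoride; it sets out from compound 1 and comes back at compound 16. Compound 1 is silylated at O7 (i-Pr3SiCl, imidazole, DMF) to 5-hydroxy-7-(triisopropylsilyloxy)chromone F9. Mitsunobu etherification with 3-methylbut-2-en-1-ol (PPh3, diisopropyl azodicarboxylate, THF), chosen because carbonate in DMF could strip the aryl silyl ether, gives 5-(prenyloxy)-7-(triisopropylsilyloxy)chromone F10. Step 5 with boronic acid 9 gives (2S)-2'-methoxy-5,4'-bis(prenyloxy)-7-(triisopropylsilyloxy)flavanone F11. Step 6 gives (2S)-5,4'-dihydroxy-2'-methoxy-5'-(1,1-dimethylallyl)-8-prenyl-7-(triisopropylsilyloxy)flavanone F12. Bu4NF buffered with AcOH in THF at 0 °C frees O7 and gives 16.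

## Further compounds

F1 | step 6 | 4-bromo-5-methoxy-2-(2-methylbut-3-en-2-yl)phenol | C=CC(C)(C)c1cc(Br)c(OC)cc1O
F2 | step 6 | 1-bromo-2-methoxy-4-(methoxymethoxy)-5-(2-methylbut-3-en-2-yl)benzene | C=CC(C)(C)c1cc(Br)c(OC)cc1OCOC
F3 | step 6 | [2-methoxy-4-(methoxymethoxy)-5-(2-methylbut-3-en-2-yl)phenyl]boronic acid | C=CC(C)(C)c1cc(B(O)O)c(OC)cc1OCOC
F4 | step 6 | (2S)-2'-methoxy-7,4'-bis(methoxymethoxy)-5'-(1,1-dimethylallyl)-5-(prenyloxy)flavanone | C=CC(C)(C)c1cc([C@@H]2CC(=O)c3c(OCC=C(C)C)cc(OCOC)cc3O2)c(OC)cc1OCOC
F5 | step 6 | (2S)-5-hydroxy-2'-methoxy-7,4'-bis(methoxymethoxy)-5'-(1,1-dimethylallyl)-8-prenylflavanone | C=CC(C)(C)c1cc([C@@H]2CC(=O)c3c(O)cc(OCOC)c(CC=C(C)C)c3O2)c(OC)cc1OCOC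
F6 | step 5 | racemic 2'-methoxy-7-(methoxymethoxy)-5,4'-bis(prenyloxy)flavanone | CC(C)=CCOc1ccc(C2CC(=O)c3c(OCC=C(C)C)cc(OCOC)cc3O2)c(OC)c1
F7 | step 5 | (2R)-2'-methoxy-7-(methoxymethoxy)-5,4'-bis(prenyloxy)flavanone | CC(C)=CCOc1ccc([C@H]2CC(=O)c3c(OCC=C(C)C)cc(OCOC)cc3O2)c(OC)c1
F8 | step 5 | (E)-1-[2-hydroxy-4-(methoxymethoxy)-6-(prenyloxy)phenyl]-3-[2-methoxy-4-(prenyloxy)phenyl]prop-2-en-1-one | CC(C)=CCOc1ccc(/C=C/C(=O)c2c(O)cc(OCOC)cc2OCC=C(C)C)c(OC)c1
F9 | step 7 | 5-hydroxy-7-(triisopropylsilyloxy)chromone | O=c1ccoc2cc(O[Si](C(C)C)(C(C)C)C(C)C)cc(O)c12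
F10 | step 7 | 5-(prenyloxy)-7-(triisopropylsilyloxy)chromone | O=c1ccoc2cc(O[Si](C(C)C)(C(C)C)C(C)C)cc(OCC=C(C)C)c12
F11 | step 7 | (2S)-2'-methoxy-5,4'-bis(prenyloxy)-7-(triisopropylsilyloxy)flavanone | CC(C)=CCOc1ccc([C@@H]2CC(=O)c3c(OCC=C(C)C)cc(O[Si](C(C)C)(C(C)C)C(C)C)cc3O2)c(OC)c1
F12 | step 7 | (2S)-5,4'-dihydroxy-2'-methoxy-5'-(1,1-dimethylallyl)-8-prenyl-7-(triisopropylsilyloxy)flavanone | C=CC(C)(C)c1cc([C@@H]2CC(=O)c3c(O)cc(O[Si](C(C)C)(C(C)C)C(C)C)c(CC=C(C)C)c3O2)c(OC)cc1O
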